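**Retrosynthetic overview**
1. Ring A is bought as 2,4-dibromoanisole (1), with OMe and both C–Br bonds in place. C6–H is the only OMe-activated position left and is the coupling site. PhI(OAc)2 (2) and TfOH (3) are the relay reagents.
2. Ring B is bought as 3',5'-dibromo-2'-hydroxyacetophenone (4). Its phenol O becomes the ether O, and its acetyl group is the latent OH.
3. Key disconnection, diaryl ether C–O bond: C6 of 1 is joined to O of 4 through iodonium salt 5 and aryloxy-λ3-iodane 6, which gives ketone 7.
4. Last disconnection, ring B C–OH bond: the aryl–acetyl C–C bond of 7 is exchanged for C–O (Baeyer–Villiger, acetate 8) to reach target 9. No ring is formed at any stage; both benzene rings are bought.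

Assumption: the target has no stereocentre and its diaryl ether axis rotates freely at room temperature. It is therefore achiral, no step has to set or keep a configuration, and the SMILES carry no stereo descriptors.

**Step 1**
Reactants: 1 2,4-dibromoanisole; 2 (diacetoxyiodo)benzene, PhI(OAc)2; 3 trifluoromethanesulfonic acid; 4 1-(3,5-dibromo-2-hydroxyphenyl)ethanone
Product: 7 1-[3,5-dibromo-2-(3,5-dibromo-2-methoxyphenoxy)phenyl]ethanone, via iodonium triflate 5 (not isolated), via aryloxy-λ3-iodane 6 (not isolated)
Conditions: 1 (1.5 equiv), 2 (1.3 equiv), 3 (2.6 equiv), CH2Cl2, 0 °C to rt, 3 h; evaporate with toluene; 4 (1.0 equiv), K2CO3 (6 equiv), MeCN, 75 °C, 12 h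
Reagents that add atoms: none
Why: Proposed new method: a transient-iodane relay that amounts to a dehydrogenative C(sp2)–H/O–H etherification in one flask; TfOH ionises PhI(OAc)2 to a cationic trivalent-iodine electrophile that substitutes 1 (electrophilic aromatic substitution) at C6, the only position activated by OMe because the para and the other ortho position carry Br, to give 5; after the acid-to-base switch the phenoxide of 4 displaces triflate at iodine to give T-shaped 6, whose ligand coupling (reductive elimination at iodine through an ipso, Meisenheimer-like transition state) moves onto oxygen the aryl group that is more electron-poor (two Br meta to iodine) and ortho-substituted, not phenyl, and expels PhI, and because no low-valent metal is present the four C–Br bonds stay untouched; the closest known reaction types are the acid-promoted condensation of ArI(OAc)2 with arenes to isolated diaryliodonium triflates, the metal-free O-arylation of phenols by isolated diaryliodonium salts, and one-pot arene C–H nitration, azidation or copper-catalysed amination through transient iodonium salts, whereas a phenol as the nucleophile of such a relay, the ortho C–H of a para-blocked dibromoanisole as its site and a 2,6-disubstituted acylphenoxide as its partner have not been shown.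

**Step 2**
Reactants: 7 1-[3,5-dibromo-2-(3,5-dibromo-2-methoxyphenoxy)phenyl]ethanone
Product: 9 3,5-dibromo-2-(3,5-dibromo-2-methoxyphenoxy)phenol, via aryl acetate 8 (not isolated)
Conditions: mCPBA (3 equiv), CF3CO2H (1 equiv), CH2Cl2, 40 °C, 24 h; reductive aqueous wash, solvent swap; K2CO3 (2 equiv), MeOH, rt, 1 h
Reagents that add atoms: mCPBA (3-chloroperoxybenzoic acid), OOC(=O)c1cccc(Cl)c1
Why: Baeyer–Villiger oxidation followed by transesterification: in an aryl methyl ketone the aryl group migrates in preference to methyl even when it is halogenated (the same acetyl-to-hydroxyl tactic is established for halogenated 2-aryloxyacetophenones), so oxygen enters only the ring B C–C(O) bond, and K2CO3/MeOH cleaves the activated aryl acetate 8 without touching OMe, the diaryl ether or any C–Br bond; no stereocentre is formed.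

**Compound list**
1 | 2,4-dibromoanisole (2,4-dibromo-1-methoxybenzene) | COc1ccc(Br)cc1Br | starting material
2 | (diacetoxyiodo)benzene, PhI(OAc)2 | CC(=O)OI(OC(C)=O)c1ccccc1 | starting material
3 | trifluoromethanesulfonic acid | OS(=O)(=O)C(F)(F)F | starting material
4 | 1-(3,5-dibromo-2-hydroxyphenyl)ethanone (3',5'-dibromo-2'-hydroxyacetophenone) | CC(=O)c1cc(Br)cc(Br)c1O | starting material
5 | (3,5-dibromo-2-methoxyphenyl)(phenyl)iodonium trifluoromethanesulfonate | COc1c(Br)cc(Br)cc1[I+]c1ccccc1.[O-]S(=O)(=O)C(F)(F)F | intermediate
6 | (2-acetyl-4,6-dibromophenoxy)(3,5-dibromo-2-methoxyphenyl)(phenyl)-λ3-iodane | COc1c(Br)cc(Br)cc1I(c1ccccc1)Oc1c(Br)cc(Br)cc1C(C)=O | intermediate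
7 | 1-[3,5-dibromo-2-(3,5-dibromo-2-methoxyphenoxy)phenyl]ethanone | COc1c(Br)cc(Br)cc1Oc1c(Br)cc(Br)cc1C(C)=O | intermediate
8 | 3,5-dibromo-2-(3,5-dibromo-2-methoxyphenoxy)phenyl acetate | COc1c(Br)cc(Br)cc1Oc1c(Br)cc(Br)cc1OC(C)=O | intermediate
9 | 3,5-dibromo-2-(3,5-dibromo-2-methoxyphenoxy)phenol | COc1c(Br)cc(Br)cc1Oc1c(O)cc(Br)cc1Br | target

Total step count: 2. Longest linear sequence: 2 (1 to 7 to 9).

**Steps most likely to fail**
The route has only two steps, so the two stages of step 1 are judged apart.

**Step 1, first stage and the relay as a whole (the proposed new step).**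
- Risk: C6 of 1 is only about as reactive as benzene. Self-condensation of 2 in TfOH or acid-induced bromine migration may therefore win. Later, phenyl may be transferred instead of the dibromoanisyl group.
- Fallback: it uses known chemistry only, sets out from 1 and comes back at 7. Ring A is iodinated first at the same C6 (NIS, CF3CO2H, rt) to give 1,5-dibromo-3-iodo-2-methoxybenzene F1. The iodine of ring A itself is then oxidised and capped with a non-transferable group (mCPBA, TsOH·H2O, MeCN, 77 °C, then 1,3,5-trimethoxybenzene). This gives the isolated salt (3,5-dibromo-2-methoxyphenyl)(2,4,6-trimethoxyphenyl)iodonium 4-methylbenzenesulfonate F2. This salt arylates 4 (K2CO3, MeCN, 75 °C) to give 7. The electron-rich, doubly ortho-substituted trimethoxyphenyl group stays on iodine.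

**Step 1, second stage.**
- Risk: the phenoxide of 4 is 2,6-disubstituted, electron-poor and chelating, so it may be too weak a partner for the ligand coupling.
- Fallback: it sets out from 5 and comes back at 9. The ring B oxygen pattern is put in place before the coupling. Purchased 2-(benzyloxy)phenol F3 is dibrominated ortho and para to its free OH (NBS, 2 equiv, MeCN, 0 °C to rt) to give 2-(benzyloxy)-4,6-dibromophenol F4, a much better nucleophile. This phenol and K2CO3 are added to 5 in place of 4 and give 1-(benzyloxy)-3,5-dibromo-2-(3,5-dibromo-2-methoxyphenoxy)benzene F5. BCl3 with pentamethylbenzene (CH2Cl2, −78 °C) removes benzyl, spares OMe and gives 9, so step 2 is no longer needed.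

**Step 2.**
- Risk: ring B is electron-poor, and its aryloxy donor is twisted out of conjugation by two ortho neighbours. The migration may be slow and the conversion incomplete.
- Fallback: it sets out from 7 and comes back at 9, and replaces the peracid migration by a radical decarboxylation.
  - Haloform cleavage (Br2, NaOH, dioxane/H2O, 0 °C) gives 3,5-dibromo-2-(3,5-dibromo-2-methoxyphenoxy)benzoic acid F6.
  - Its lithium carboxylate (LiOH) is irradiated (390 nm LED, MeCN, 35 °C) with Cu(OTf)2 and Cu(O2CC4H3S), copper thiophene-2-carboxylate.
  - Ligand-to-metal charge transfer in the divalent copper carboxylate is followed by loss of CO2. Divalent copper captures the aryl radical, and C–O reductive elimination from trivalent copper gives 3,5-dibromo-2-(3,5-dibromo-2-methoxyphenoxy)phenyl thiophene-2-carboxylate F7.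
  - LiOH in THF/H2O then gives 9.

**Further compounds**
F1 | step 1 | 1,5-dibromo-3-iodo-2-methoxybenzene | COc1c(Br)cc(Br)cc1I
F2 | step 1 | (3,5-dibromo-2-methoxyphenyl)(2,4,6-trimethoxyphenyl)iodonium 4-methylbenzenesulfonate | COc1c(Br)cc(Br)cc1[I+]c1c(OC)cc(OC)cc1OC.Cc1ccc(cc1)S([O-])(=O)=O
F3 | step 1 | 2-(benzyloxy)phenol | Oc1ccccc1OCc1ccccc1
F4 | step 1 | 2-(benzyloxy)-4,6-dibromophenol | Oc1c(Br)cc(Br)cc1OCc1ccccc1
F5 | step 1 | 1-(benzyloxy)-3,5-dibromo-2-(3,5-dibromo-2-methoxyphenoxy)benzene | COc1c(Br)cc(Br)cc1Oc1c(Br)cc(Br)cc1OCc1ccccc1
F6 | step 2 | 3,5-dibromo-2-(3,5-dibromo-2-methoxyphenoxy)benzoic acid | COc1c(Br)cc(Br)cc1Oc1c(Br)cc(Br)cc1C(O)=O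
F7 | step 2 | 3,5-dibromo-2-(3,5-dibromo-2-methoxyphenoxy)phenyl thiophene-2-carboxylate | COc1c(Br)cc(Br)cc1Oc1c(Br)cc(Br)cc1OC(=O)c1cccs1
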